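**Retrosynthetic overview**

- The strategy rests on the C2–C1' bond that joins the pyranone ring to the B ring inside the seven-membered oxepine (C2, C3, C9, C10, O, C2', C1'), and on C2–H being the most acidic and accessible C–H of a 3-alkylchromone.
- Target 21 ⇐ desilylation ⇐ Suzuki coupling at C6–I ⇐ C6 iodination ortho to the free 5-OH of tetracycle 16.
- Tetracycle 16 ⇐ bromo-chromone 15 by intramolecular Pd C–H arylation (C2–C1').
- Chromone 15 ⇐ one-carbon annulation of 2,6-dihydroxyaryl ketone 13 ⇐ aryllithium 11 (from 5-methoxyresorcinol) + δ-lactone 8.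
- Lactone 8 ⇐ Mitsunobu inversion of L-glutamate-derived (S)-hydroxy diester 3 with bromophenol 5, then MeMgBr. Ring order: A and B rings are bought, the pyranone ring is made in step 10, the oxepine in step 11.

Key step: step 11

Remark: flavone numbering is used (A ring C5–C8, pyranone O1–C4, B ring C1'–C6', bridge C3–C9H2–C10H–O–C2'). The B-ring hydroxyl is carried as a triisopropylsilyl ether, not an acetal, because the A-ring MOM ethers needed for ortho-lithiation must be cleaved with acid while the B-ring oxygen stays protected until after the C6 iodination.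

**Route**

Step 1
Reactants: 1 L-glutamic acid 5-tert-butyl ester
Product: 2 (S)-5-tert-butoxy-2-hydroxy-5-oxopentanoic acid
Conditions: NaNO2, AcOH/H2O, 0 °C → rt
Reagents that add atoms: water, O
Why: Diazotisation of the α-amino acid; the carboxylate displaces N2 to an α-lactone that water opens, so the double inversion should keep C2 as S, and the dilute acetic acid should spare the tert-butyl ester.

Step 2
Reactants: 2 (S)-5-tert-butoxy-2-hydroxy-5-oxopentanoic acid
Product: 3 5-tert-butyl 1-methyl (S)-2-hydroxypentanedioate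
Conditions: MeI, KHCO3, DMF, rt
Reagents that add atoms: iodomethane, CI
Why: Carboxylate O-alkylation under bicarbonate, too weak a base to alkylate the secondary alcohol or epimerise C2.

Step 3
Reactants: 4 4-bromoresorcinol
Product: 5 2-bromo-5-(triisopropylsilyloxy)phenol
Conditions: TIPSCl (1.05 equiv), imidazole, CH2Cl2, 0 °C
Reagents that add atoms: chlorotriisopropylsilane, CC(C)[Si](Cl)(C(C)C)C(C)C
Why: Sterically controlled monosilylation; the bulky silyl chloride should take the hydroxyl para to bromine and leave the hindered hydroxyl ortho to bromine free.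

Step 4
Reactants: 3 5-tert-butyl 1-methyl (S)-2-hydroxypentanedioate; 5 2-bromo-5-(triisopropylsilyloxy)phenol
Product: 6 5-tert-butyl 1-methyl (R)-2-[2-bromo-5-(triisopropylsilyloxy)phenoxy]pentanedioate
Conditions: PPh3, DIAD, THF, 0 °C → rt
Reagents that add atoms: none
Why: Mitsunobu etherification of an α-hydroxy ester with an acidic ortho-bromophenol; SN2 displacement of the oxyphosphonium inverts C2 from S to R, which is the C10 configuration of the target.

Step 5
Reactants: 6 5-tert-butyl 1-methyl (R)-2-[2-bromo-5-(triisopropylsilyloxy)phenoxy]pentanedioate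
Product: 7 tert-butyl (R)-4-[2-bromo-5-(triisopropylsilyloxy)phenoxy]-5-hydroxy-5-methylhexanoate
Conditions: MeMgBr (2.5 equiv), THF, −78 → −20 °C; sat. NH4Cl
Reagents that add atoms: methylmagnesium bromide, C[Mg]Br
Why: Double Grignard addition to the α-aryloxy methyl ester, which is far more electrophilic than the hindered tert-butyl ester; at low temperature the α-stereocentre should not enolise.

Step 6
Reactants: 7 tert-butyl (R)-4-[2-bromo-5-(triisopropylsilyloxy)phenoxy]-5-hydroxy-5-methylhexanoate
Product: 8 (R)-5-[2-bromo-5-(triisopropylsilyloxy)phenoxy]-6,6-dimethyloxan-2-one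
Conditions: NaH (1.1 equiv), THF, 0 °C → rt; AcOH
Reagents that add atoms: none
Why: Base-mediated lactonisation (intramolecular transesterification); the tertiary alkoxide closes the six-membered ring with loss of tert-butoxide, helped by the gem-dimethyl group, and no cation forms next to C10.

Step 7
Reactants: 9 5-methoxyresorcinol
Product: 10 1-methoxy-3,5-bis(methoxymethoxy)benzene
Conditions: MOMCl, i-Pr2NEt, CH2Cl2, 0 °C → rt
Reagents that add atoms: chloromethyl methyl ether, COCCl
Why: Standard bis-O-alkylation of the phenols, which installs the two groups that direct the lithiation.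

Step 8
Reactants: 10 1-methoxy-3,5-bis(methoxymethoxy)benzene; 8 (R)-5-[2-bromo-5-(triisopropylsilyloxy)phenoxy]-6,6-dimethyloxan-2-one
Product: 12 (R)-4-[2-bromo-5-(triisopropylsilyloxy)phenoxy]-5-hydroxy-1-[4-methoxy-2,6-bis(methoxymethoxy)phenyl]-5-methylhexan-1-one, via [4-methoxy-2,6-bis(methoxymethoxy)phenyl]lithium 11 (not isolated)
Conditions: 10 (1.3 equiv), n-BuLi (1.25 equiv), THF, 0 °C; then 8, −78 → −40 °C; sat. NH4Cl
Reagents that add atoms: none
Why: Directed ortho-lithiation between the two chelating MOM ethers, then acyl substitution on the δ-lactone, whose lithium hemiketal and the hindered ketone resist a second addition; the doubly ortho-alkoxy-stabilised aryllithium should not exchange with the B-ring bromide at −78 °C.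

Step 9
Reactants: 12 (R)-4-[2-bromo-5-(triisopropylsilyloxy)phenoxy]-5-hydroxy-1-[4-methoxy-2,6-bis(methoxymethoxy)phenyl]-5-methylhexan-1-one
Product: 13 (R)-4-[2-bromo-5-(triisopropylsilyloxy)phenoxy]-1-(2,6-dihydroxy-4-methoxyphenyl)-5-hydroxy-5-methylhexan-1-one
Conditions: 3 M HCl, MeOH, 45 °C
Reagents that add atoms: none
Why: Acid-catalysed acetal cleavage of the two MOM ethers ortho to the ketone; the aryl silyl ether is acid-stable and the hydrogen-bonded dihydroxyaryl ketone should resist ketalisation by the tertiary alcohol.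

Step 10
Reactants: 13 (R)-4-[2-bromo-5-(triisopropylsilyloxy)phenoxy]-1-(2,6-dihydroxy-4-methoxyphenyl)-5-hydroxy-5-methylhexan-1-one
Product: 15 (R)-3-[2-(2-bromo-5-triisopropylsilyloxyphenoxy)-3-hydroxy-3-methylbutyl]-5-hydroxy-7-methoxychromen-4-one, via dimethylaminomethylidene ketone 14 (not isolated)
Conditions: DMF-DMA (3 equiv), toluene, 90 °C; then 1 M HCl, THF, rt
Reagents that add atoms: N,N-dimethylformamide dimethyl acetal, COC(OC)N(C)C
Why: Enaminone formation at the ketone α-CH2 and addition–elimination by an ortho phenol (loss of dimethylamine) is the standard route from 2-hydroxyaryl alkyl ketones to 3-alkylchromones; either phenol gives the same chromone and the other becomes the chelated 5-OH.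

Step 11
Reactants: 15 (R)-3-[2-(2-bromo-5-triisopropylsilyloxyphenoxy)-3-hydroxy-3-methylbutyl]-5-hydroxy-7-methoxychromen-4-one
Product: 16 (R)-5-hydroxy-10-(2-hydroxypropan-2-yl)-7-methoxy-4'-triisopropylsilyloxy oxepinoflavone (tetracycle with C2–C1' bond and C3–C9H2–C10H–O–C2' bridge)
Conditions: Pd(OAc)2 (10 mol%), PCy3·HBF4 (20 mol%), PivOH (30 mol%), K2CO3 (2.5 equiv), DMA (0.02 M), 110 °C, argon
Reagents that add atoms: none
Why: Pd(0)/PCy3 inserts into the C1'–Br bond and, after bromide–pivalate exchange, pivalate cleaves the C2–H bond next to O1 by concerted metalation–deprotonation (or the arylpalladium adds across C2=C3 to a C3 palladium enolate that loses HPd with base), and reductive elimination forms C2–C1'. The closest known reaction type is the palladium-catalysed intramolecular direct arylation of heteroarene C–H bonds by tethered aryl bromides, which includes arylation at chromone C2 and closure of seven-membered biaryl rings. The oxepine (C2, C3, C9, C10, O, C2', C1') closes by C(sp2)–C(sp2) bond formation through an eight-membered palladacycle, 7-endo with respect to C2=C3 in the insertion picture. No stereocentre is formed, and C10 lies outside the reacting atoms, so its R configuration should be kept. The step needs C2–H arylation to win over hydrodebromination, over A-ring C–H bonds and over O-arylation by the tertiary hydroxyl; C3 is blocked by the tether, the A ring is out of reach of the short tether, C2–H is the most acidic C–H, and PCy3 with carbonate does not support C–O reductive elimination. Dry, dilute conditions should limit reduction of the bromide and cleavage of the silyl ether.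

Step 12
Reactants: 16 (R)-5-hydroxy-10-(2-hydroxypropan-2-yl)-7-methoxy-4'-triisopropylsilyloxy oxepinoflavone
Product: 17 (R)-5-hydroxy-10-(2-hydroxypropan-2-yl)-6-iodo-7-methoxy-4'-triisopropylsilyloxy oxepinoflavone
Conditions: BnMe3N·ICl2 (1.05 equiv), CaCO3, CH2Cl2/MeOH, rt
Reagents that add atoms: benzyltrimethylammonium dichloroiodate, C[N+](C)(C)Cc1ccccc1.Cl[I-]Cl
Why: Electrophilic aromatic iodination under conditions that iodinate free phenols but not aryl ethers, which on 5-hydroxy-7-methoxyflavones goes ortho to the chelated 5-OH (C6); the B ring is fully etherified and its 3' and 5' positions are shielded by the silyl group.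

Step 13
Reactants: 18 3-methylbut-1-yne
Product: 19 (E)-4,4,5,5-tetramethyl-2-(3-methylbut-1-enyl)-1,3,2-dioxaborolane
Conditions: HBpin, Cp2Zr(H)Cl (5 mol%), Et3N (10 mol%), sealed tube, 40 °C
Reagents that add atoms: pinacolborane, [H]B1OC(C)(C)C(C)(C)O1
Why: Zirconium-catalysed hydroboration of a terminal alkyne; syn anti-Markovnikov addition of B–H fixes the E geometry.

Step 14
Reactants: 17 (R)-5-hydroxy-10-(2-hydroxypropan-2-yl)-6-iodo-7-methoxy-4'-triisopropylsilyloxy oxepinoflavone; 19 (E)-4,4,5,5-tetramethyl-2-(3-methylbut-1-enyl)-1,3,2-dioxaborolane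
Product: 20 (R)-5-hydroxy-10-(2-hydroxypropan-2-yl)-7-methoxy-6-[(E)-3-methylbut-1-enyl]-4'-triisopropylsilyloxy oxepinoflavone
Conditions: Pd(dppf)Cl2 (5 mol%), K2CO3, 1,4-dioxane/H2O, 80 °C
Reagents that add atoms: none
Why: Suzuki–Miyaura coupling of the aryl iodide with an alkenylboronate proceeds with retention of alkene geometry and tolerates the chelated 5-OH; any silyl loss here is harmless because the next step removes the group.

Step 15
Reactants: 20 (R)-5-hydroxy-10-(2-hydroxypropan-2-yl)-7-methoxy-6-[(E)-3-methylbut-1-enyl]-4'-triisopropylsilyloxy oxepinoflavone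
Product: 21 target CNP0216454.1
Conditions: TBAF, AcOH, THF, 0 °C
Reagents that add atoms: none
Why: Fluoride cleavage of the aryl silyl ether under buffered conditions, which should leave the alkene, the tertiary alcohol, the chromone and C10 untouched.

**Compound list**

1 | L-glutamic acid 5-tert-butyl ester | N[C@@H](CCC(=O)OC(C)(C)C)C(=O)O | starting material
2 | (S)-5-tert-butoxy-2-hydroxy-5-oxopentanoic acid | CC(C)(C)OC(=O)CC[C@@H](C(=O)O)O | intermediate
3 | 5-tert-butyl 1-methyl (S)-2-hydroxypentanedioate | CC(C)(C)OC(=O)CC[C@@H](C(=O)OC)O | intermediate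
4 | 4-bromoresorcinol | Oc1ccc(Br)c(O)c1 | starting material
5 | 2-bromo-5-(triisopropylsilyloxy)phenol | Oc1cc(O[Si](C(C)C)(C(C)C)C(C)C)ccc1Br | intermediate
6 | 5-tert-butyl 1-methyl (R)-2-[2-bromo-5-(triisopropylsilyloxy)phenoxy]pentanedioate | CC(C)(C)OC(=O)CC[C@H](C(=O)OC)Oc1cc(O[Si](C(C)C)(C(C)C)C(C)C)ccc1Br | intermediate
7 | tert-butyl (R)-4-[2-bromo-5-(triisopropylsilyloxy)phenoxy]-5-hydroxy-5-methylhexanoate | CC(C)(C)OC(=O)CC[C@H](C(C)(C)O)Oc1cc(O[Si](C(C)C)(C(C)C)C(C)C)ccc1Br | intermediate
8 | (R)-5-[2-bromo-5-(triisopropylsilyloxy)phenoxy]-6,6-dimethyloxan-2-one | CC1(C)OC(=O)CC[C@H]1Oc2cc(O[Si](C(C)C)(C(C)C)C(C)C)ccc2Br | intermediate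
9 | 5-methoxyresorcinol | COc1cc(O)cc(O)c1 | starting material
10 | 1-methoxy-3,5-bis(methoxymethoxy)benzene | COCOc1cc(OC)cc(OCOC)c1 | intermediate
11 | [4-methoxy-2,6-bis(methoxymethoxy)phenyl]lithium | [Li]c1c(OCOC)cc(OC)cc1OCOC | intermediate
12 | (R)-4-[2-bromo-5-(triisopropylsilyloxy)phenoxy]-5-hydroxy-1-[4-methoxy-2,6-bis(methoxymethoxy)phenyl]-5-methylhexan-1-one | COCOc1cc(OC)cc(OCOC)c1C(=O)CC[C@H](C(C)(C)O)Oc2cc(O[Si](C(C)C)(C(C)C)C(C)C)ccc2Br | intermediate
13 | (R)-4-[2-bromo-5-(triisopropylsilyloxy)phenoxy]-1-(2,6-dihydroxy-4-methoxyphenyl)-5-hydroxy-5-methylhexan-1-one | COc1cc(O)c(C(=O)CC[C@H](C(C)(C)O)Oc2cc(O[Si](C(C)C)(C(C)C)C(C)C)ccc2Br)c(O)c1 | intermediate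
14 | (R,E)-4-[2-bromo-5-(triisopropylsilyloxy)phenoxy]-1-(2,6-dihydroxy-4-methoxyphenyl)-2-[(dimethylamino)methylidene]-5-hydroxy-5-methylhexan-1-one (drawn with NMe2 trans to the carbonyl) | COc1cc(O)c(C(=O)/C(C[C@H](C(C)(C)O)Oc2cc(O[Si](C(C)C)(C(C)C)C(C)C)ccc2Br)=C/N(C)C)c(O)c1 | intermediate
15 | (R)-3-[2-(2-bromo-5-(triisopropylsilyloxy)phenoxy)-3-hydroxy-3-methylbutyl]-5-hydroxy-7-methoxychromen-4-one | COc1cc2occ(C[C@H](C(C)(C)O)Oc3cc(O[Si](C(C)C)(C(C)C)C(C)C)ccc3Br)c(=O)c2c(O)c1 | intermediate
16 | (R)-5-hydroxy-7-methoxy tetracycle, 10-(2-hydroxypropan-2-yl), 4'-O-TIPS (oxepine closed by C2–C1') | COc1cc2oc3c(c(=O)c2c(O)c1)C[C@H](C(C)(C)O)Oc1cc(O[Si](C(C)C)(C(C)C)C(C)C)ccc1-3 | intermediate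
17 | 6-iodo derivative of 16 | COc1cc2oc3c(c(=O)c2c(O)c1I)C[C@H](C(C)(C)O)Oc1cc(O[Si](C(C)C)(C(C)C)C(C)C)ccc1-3 | intermediate
18 | 3-methylbut-1-yne | CC(C)C#C | starting material
19 | (E)-4,4,5,5-tetramethyl-2-(3-methylbut-1-enyl)-1,3,2-dioxaborolane | CC(C)/C=C/B1OC(C)(C)C(C)(C)O1 | intermediate
20 | 6-[(E)-3-methylbut-1-enyl] derivative of 16 (4'-O-TIPS) | COc1cc2oc3c(c(=O)c2c(O)c1/C=C/C(C)C)C[C@H](C(C)(C)O)Oc1cc(O[Si](C(C)C)(C(C)C)C(C)C)ccc1-3 | intermediate
21 | CNP0216454.1, (R)-configured at C10 | COc1cc2oc3c(c(=O)c2c(O)c1/C=C/C(C)C)C[C@H](C(C)(C)O)Oc1cc(O)ccc1-3 | target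

**Step count**

Total steps: 15. Longest linear sequence: 12 (steps 1, 2, 4, 5, 6, 8, 9, 10, 11, 12, 14, 15).

**Steps most likely to fail**

1. Step 11. The arylpalladium bromide may be reduced (hydrodebromination) faster than it reaches C2–H, palladium may be held by the 5-phenoxide/4-keto chelate, or the silyl ether may be lost under hot carbonate. Fallback, from 15, returning at 16: Miyaura borylation (B2pin2, Pd(dppf)Cl2, KOAc, dioxane, 80 °C) should give the pinacol boronate of 15 (Bpin in place of Br) F1. A base-free Pd(II)-catalysed oxidative Heck-type cyclisation (Pd(TFA)2, 1,10-phenanthroline, O2, DMSO/AcOH, 80 °C) then joins C1' to C2 by transmetalation, insertion into C2=C3 and β-hydride elimination. This is the known oxidative coupling of arylboron reagents with chromones at C2; no aryl halide remains to be reduced and the 5-OH stays protonated.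

2. Step 12. Iodination may go to C8 (para to the 5-OH) or to the B ring (C3'/C5') instead of C6, or proceed twice. Fallback, from 16, returning at 20: magnesium-mediated ortho-formylation (MgCl2, Et3N, paraformaldehyde, MeCN, reflux) delivers the electrophile inside the magnesium 5-phenoxide chelate and should give only the 6-formyl tetracycle F2. The olefination partner is made from 1-phenyl-1H-tetrazole-5-thiol and isobutyl bromide (K2CO3, acetone), giving 5-(isobutylsulfanyl)-1-phenyl-1H-tetrazole F3, which is oxidised (H2O2, ammonium molybdate, EtOH) to 5-(isobutylsulfonyl)-1-phenyl-1H-tetrazole F4. Julia–Kocienski olefination of F2 with F4 (KHMDS, excess, DME, −60 °C → rt) should give the (E)-alkene 20 directly.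

3. Step 10. The amide acetal may O-methylate a free phenol, the reaction may stall at the enaminone, or acetal exchange may occur at the tertiary alcohol. Fallback, from 12, returning at 15: Claisen formylation of the MOM-protected ketone (LDA, 2.2 equiv, THF, −78 °C; ethyl formate) should give the hydroxymethylene ketone F5, with no free phenol present. Treatment with 3 M HCl in MeOH at 45 °C then cleaves both MOM ethers and cyclodehydrates the resulting 2-hydroxyaryl β-keto aldehyde to chromone 15, bypassing 13.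

**Further compounds**

F1 | step 11 | (R)-5-hydroxy-3-[3-hydroxy-3-methyl-2-(2-(4,4,5,5-tetramethyl-1,3,2-dioxaborolan-2-yl)-5-(triisopropylsilyloxy)phenoxy)butyl]-7-methoxychromen-4-one | COc1cc2occ(C[C@H](C(C)(C)O)Oc3cc(O[Si](C(C)C)(C(C)C)C(C)C)ccc3B4OC(C)(C)C(C)(C)O4)c(=O)c2c(O)c1
F2 | step 12 | 6-formyl derivative of 16 | COc1cc2oc3c(c(=O)c2c(O)c1C=O)C[C@H](C(C)(C)O)Oc1cc(O[Si](C(C)C)(C(C)C)C(C)C)ccc1-3
F3 | step 12 | 5-(isobutylsulfanyl)-1-phenyl-1H-tetrazole | CC(C)CSc1nnnn1-c2ccccc2
F4 | step 12 | 5-(isobutylsulfonyl)-1-phenyl-1H-tetrazole | CC(C)CS(=O)(=O)c1nnnn1-c2ccccc2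
F5 | step 10 | (R,Z)-4-[2-bromo-5-(triisopropylsilyloxy)phenoxy]-5-hydroxy-2-(hydroxymethylidene)-1-[4-methoxy-2,6-bis(methoxymethoxy)phenyl]-5-methylhexan-1-one | COCOc1cc(OC)cc(OCOC)c1C(=O)/C(C[C@H](C(C)(C)O)Oc2cc(O[Si](C(C)C)(C(C)C)C(C)C)ccc2Br)=C\O
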